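The seven-membered carbocycle of the target (octahydrocyclohepta[b]furan-2-one numbering) is disconnected at C3a–C4 and C7–C8. C4 (secondary carbinol) and C8 (acyloxy carbon) are latent aldehydes, C7 (tertiary carbinol next to the acyl carbon) is a thioester enolate carbon, and C3a, allylic to the exocyclic C3 methylidene, is the γ-carbon of a 2-(methoxycarbonyl)allyl metal. In one pot, the enolate of oxolane thioester 18 (a masked 4-formyl-2-hydroxy thioester) adds to aldehyde 10 (C7–C8), the lactol is unmasked, and indium closes the ring by intramolecular Barbier allylation (C3a–C4); four stereocentres are set. Lactone, angelate and enone follow.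

Key step: step 11

Assumption: in step 9 the (2R,5R)-imidazolidinone is taken to shield the face of the iminium ion that leads to the (3S) adduct; should the sense prove opposite, its enantiomer is used.

Step 1
Reactants: 1 (2S)-but-3-ene-1,2-diol; 2 4-methoxybenzaldehyde dimethyl acetal
Product: 3 (4S)-4-ethenyl-2-(4-methoxyphenyl)-1,3-dioxolane (C2 epimers)
Conditions: PPTS (cat.), CH2Cl2, rt
Reagents that add atoms: none
Why: Acid-catalysed transacetalisation of the 1,2-diol gives the five-membered 4-methoxybenzylidene acetal and does not touch the stereocentre of 1.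

Step 2
Reactants: 3 (4S)-4-ethenyl-2-(4-methoxyphenyl)-1,3-dioxolane
Product: 4 (2S)-2-[(4-methoxyphenyl)methoxy]but-3-en-1-ol
Conditions: i-Bu2AlH, CH2Cl2, −78 to 0 °C
Reagents that add atoms: none
Why: Reductive acetal opening, in which aluminium binds the less hindered primary oxygen and hydride goes to the benzylic carbon, should leave the 4-methoxybenzyl (PMB) ether on the secondary oxygen.

Step 3
Reactants: 4 (2S)-2-[(4-methoxyphenyl)methoxy]but-3-en-1-ol
Product: 5 (2S)-2-[(4-methoxyphenyl)methoxy]but-3-enal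
Conditions: Dess–Martin periodinane, NaHCO3, CH2Cl2, 0 °C (used crude)
Reagents that add atoms: none
Why: Buffered Dess–Martin oxidation stops at the aldehyde and is mild enough to preserve the α-alkoxy stereocentre.

Step 4
Reactants: 5 (2S)-2-[(4-methoxyphenyl)methoxy]but-3-enal; 6 methyl propiolate
Product: 8 methyl (4S)-3-hydroxy-4-[(4-methoxyphenyl)methoxy]-2-methylidenehex-5-enoate (C3 epimers), via vinylalane 7 (not isolated)
Conditions: 6, i-Bu2AlH, HMPA, THF, 0 °C; then 5, 0 °C to rt
Reagents that add atoms: none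
Why: Hydroalumination of the ynoate puts aluminium on the α-carbon and this vinylalane adds to the aldehyde to give the Baylis–Hillman-type adduct without base, so C4 should not epimerise; the C3 configuration is irrelevant because C3 becomes sp2 in step 5.

Step 5
Reactants: 8 methyl (4S)-3-hydroxy-4-[(4-methoxyphenyl)methoxy]-2-methylidenehex-5-enoate
Product: 9 methyl (2Z,4S)-2-(chloromethyl)-4-[(4-methoxyphenyl)methoxy]hexa-2,5-dienoate
Conditions: NCS, Me2S, CH2Cl2, −20 to 0 °C
Reagents that add atoms: N-chlorosuccinimide, O=C1CCC(=O)N1Cl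
Why: Corey–Kim activation of the allylic alcohol followed by SN2′ attack of chloride on the methylidene carbon should give the rearranged primary allylic chloride as the (Z)-isomer (C4 cis to CH2Cl), as is usual for aldehyde-derived Baylis–Hillman adducts.

Step 6
Reactants: 9 methyl (2Z,4S)-2-(chloromethyl)-4-[(4-methoxyphenyl)methoxy]hexa-2,5-dienoate
Product: 10 methyl (2Z,4R)-2-(chloromethyl)-4-[(4-methoxyphenyl)methoxy]-5-oxopent-2-enoate
Conditions: O3, CH2Cl2, −78 °C (Sudan Red 7B end point); then PPh3 (used at once)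
Reagents that add atoms: ozone, [O-][O+]=O
Why: Ozonolysis should cleave the electron-richer terminal vinyl group selectively over the trisubstituted acrylate double bond and give the α-alkoxy aldehyde.

Step 7
Reactants: 11 ethyl 2-[(tert-butyldimethylsilyl)oxy]acetate; 12 ethanethiol
Product: 14 S-ethyl 2-[(tert-butyldimethylsilyl)oxy]ethanethioate, via aluminium thiolate 13 (not isolated)
Conditions: AlMe3, CH2Cl2, 0 °C to rt
Reagents that add atoms: none
Why: The aluminium thiolate Me2AlSEt formed in the flask converts the ester into the thioester (ester–thioester exchange).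

Step 8
Reactants: 14 S-ethyl 2-[(tert-butyldimethylsilyl)oxy]ethanethioate
Product: 15 tert-butyl{[2-(ethylsulfanyl)-2-[(trimethylsilyl)oxy]ethenyl]oxy}dimethylsilane (double-bond isomers)
Conditions: LiN(i-Pr)2, Me3SiCl, THF, −78 °C
Reagents that add atoms: chlorotrimethylsilane, C[Si](C)(C)Cl
Why: Kinetic enolisation of the thioester with in-situ O-silylation gives the silyl ketene thioacetal.

Step 9
Reactants: 15 silyl ketene thioacetal; 16 (E)-but-2-enal
Product: 17 S-ethyl (3S)-2-[(tert-butyldimethylsilyl)oxy]-3-methyl-5-oxopentanethioate (C2 epimers)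
Conditions: (2R,5R)-5-benzyl-2-tert-butyl-3-methylimidazolidin-4-one·CF3CO2H (20 mol %), CH2Cl2/H2O, −70 °C
Reagents that add atoms: none
Why: In this organocatalytic Mukaiyama–Michael addition the chiral iminium ion of the enal is attacked at C3 from its unshielded face, which sets the methyl-bearing stereocentre; the C2 configuration is irrelevant because C2 is enolised in step 11.

Step 10
Reactants: 17 S-ethyl (3S)-2-[(tert-butyldimethylsilyl)oxy]-3-methyl-5-oxopentanethioate
Product: 18 S-ethyl (3S)-5-methoxy-3-methyloxolane-2-carbothioate (C2/C5 isomers)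
Conditions: AcCl (0.2 equiv), MeOH, 0 °C to rt
Reagents that add atoms: methanol, CO
Why: Methanolic HCl removes the silyl ether and the freed hydroxyl closes onto the aldehyde (5-exo), so the cyclic methyl acetal masks both the aldehyde and the hydroxyl.

Step 11
Reactants: 18 S-ethyl (3S)-5-methoxy-3-methyloxolane-2-carbothioate; 10 methyl (2Z,4R)-2-(chloromethyl)-4-[(4-methoxyphenyl)methoxy]-5-oxopent-2-enoate
Product: 21 methyl 2-[(1S,2S,4S,5S,6S,7R)-5-[(ethylsulfanyl)carbonyl]-2,5,6-trihydroxy-7-[(4-methoxyphenyl)methoxy]-4-methylcycloheptyl]prop-2-enoate, via aldol adduct 19 (not isolated), via lactol 20 (not isolated)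
Conditions: 18, LiN(i-Pr)2, THF, −78 °C; MgBr2·OEt2; 10, −78 °C; then 1 M aq. HCl, rt; then indium powder, NaI (0.3 equiv), THF/H2O (0.005 M), pH 4, rt
Reagents that add atoms: water, O
Why: The magnesium enolate of 18 (planar at C2 of the oxolane) adds to aldehyde 10 in a chelation-controlled aldol reaction, acid then hydrolyses the methyl acetal to lactol 20, and the allylindium reagent formed from the allylic chloride (iodide shuttle) adds through its γ-carbon to the small equilibrium share of free aldehyde; the closest known reaction types are the Cram-chelate aldol addition of thioester enolates to α-alkoxy aldehydes and the intramolecular Barbier allylation of 2-(halomethyl)acrylates used to close carbocycles of α-methylene lactone terpenoids. The seven-membered ring is closed in the second event by 7-exo-trig attack on the aldehyde through a chair-like Zimmerman–Traxler transition state. The quaternary carbon C5 of 21 is set by approach of the aldehyde trans to the neighbouring ring methyl group of the oxolane enolate, and the adjacent carbinol C6 by the magnesium chelate between the aldehyde oxygen and the PMB ether, which gives the 1,2-syn (threo) dioxygen pattern. At C1 the allyl metal reacts on the alkene face that keeps the allylic hydrogen of C7 in the plane of the (Z)-alkene (1,3-allylic strain), which places the acrylate branch trans to the PMB ether; at C2 the (Z)-geometry forces the C7 substituent axial in the chair, so the tethered aldehyde can only bind with its chain equatorial and the new hydroxyl ends up cis to the acrylate branch. The step needs chemoselectivity (enolate to aldehyde and not to the allylic chloride, allylindium to aldehyde and not to thioester or ester) and ring closure in preference to dimerisation, which should be secured by the low temperature and cold quench of the first stage, by the inertness of allylindium reagents towards esters and thioesters, and by high dilution.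

Step 12
Reactants: 21 cycloheptane triol
Product: 22 methyl 2-[(1R,2S,4S,5S,6S,7R)-5-[(ethylsulfanyl)carbonyl]-5,6-dihydroxy-7-[(4-methoxyphenyl)methoxy]-4-methyl-2-[(triethylsilyl)oxy]cycloheptyl]prop-2-enoate
Conditions: Et3SiCl (1.05 equiv), imidazole, CH2Cl2, −40 °C
Reagents that add atoms: chlorotriethylsilane, CC[Si](Cl)(CC)CC
Why: Silylation should be selective for the C2 hydroxyl, flanked by CH and CH2, over the C6 hydroxyl next to the quaternary carbon and over the tertiary hydroxyl.

Step 13
Reactants: 22 C2 silyl ether; 23 angelic acid [(2Z)-2-methylbut-2-enoic acid]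
Product: 25 methyl 2-[(1R,2S,4S,5S,6S,7R)-5-[(ethylsulfanyl)carbonyl]-5-hydroxy-7-[(4-methoxyphenyl)methoxy]-4-methyl-6-{[(2Z)-2-methylbut-2-enoyl]oxy}-2-[(triethylsilyl)oxy]cycloheptyl]prop-2-enoate, via mixed anhydride 24 (not isolated)
Conditions: 23, 2,4,6-trichlorobenzoyl chloride, Et3N, toluene, rt; then 22, 80 °C
Reagents that add atoms: none
Why: Yamaguchi esterification through the mixed anhydride acylates the hindered secondary hydroxyl without nucleophilic catalyst, which should avoid isomerisation of the (Z)-alkene to the tiglate, and the tertiary hydroxyl does not react.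

Step 14
Reactants: 25 angelate thioester; 26 (E)-prop-1-enylboronic acid
Product: 27 methyl 2-[(1R,2S,4S,5S,6S,7R)-5-[(2E)-but-2-enoyl]-5-hydroxy-7-[(4-methoxyphenyl)methoxy]-4-methyl-6-{[(2Z)-2-methylbut-2-enoyl]oxy}-2-[(triethylsilyl)oxy]cycloheptyl]prop-2-enoate
Conditions: Pd2(dba)3 (2.5 mol %), tri(2-furyl)phosphine, Cu(O2CC4H3S) (copper thiophene-2-carboxylate, 1.5 equiv), THF, 50 °C
Reagents that add atoms: none
Why: In the Liebeskind–Srogl coupling zerovalent palladium inserts into the C–S bond and the copper carboxylate mediates transfer of the alkenyl group from boron under neutral conditions, so the ketone should form with retention of the (E)-geometry beside acrylate, angelate and free tertiary hydroxyl.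

Step 15
Reactants: 27 enone PMB ether
Product: 29 (3aR,4S,6S,7S,8S,8aR)-7-[(2E)-but-2-enoyl]-7-hydroxy-6-methyl-3-methylidene-2-oxo-4-[(triethylsilyl)oxy]octahydro-2H-cyclohepta[b]furan-8-yl (2Z)-2-methylbut-2-enoate, via hydroxy ester 28 (not isolated)
Conditions: DDQ, CH2Cl2/pH 7 buffer, 0 °C to rt; then PPTS (cat.), toluene, 60 °C
Reagents that add atoms: none
Why: Oxidative PMB cleavage frees the C7 hydroxyl (cycloheptane numbering), the only hydroxyl that can reach the acrylate ester while the C2 oxygen is silylated, so acid-catalysed 5-exo-trig lactonisation should give the trans-fused α-methylene-γ-butyrolactone.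

Step 16
Reactants: 29 silylated lactone
Product: 30 (3aS,4S,6S,7S,8S,8aR)-7-[(2E)-but-2-enoyl]-4,7-dihydroxy-6-methyl-3-methylidene-2-oxooctahydro-2H-cyclohepta[b]furan-8-yl (2Z)-2-methylbut-2-enoate (target)
Conditions: HF·pyridine, THF, 0 °C
Reagents that add atoms: none
Why: Fluoride cleavage of the triethylsilyl ether under weakly acidic conditions should leave the α-methylene lactone, the enone and the angelate untouched.

Compound list

1 | (2S)-but-3-ene-1,2-diol | O[C@@H](C=C)CO | starting material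
2 | 4-methoxybenzaldehyde dimethyl acetal | COc1ccc(C(OC)OC)cc1 | starting material
3 | (4S)-4-ethenyl-2-(4-methoxyphenyl)-1,3-dioxolane (C2 epimers) | COc1ccc(C2OC[C@H](C=C)O2)cc1 | intermediate
4 | (2S)-2-[(4-methoxyphenyl)methoxy]but-3-en-1-ol | COc1ccc(CO[C@@H](C=C)CO)cc1 | intermediate
5 | (2S)-2-[(4-methoxyphenyl)methoxy]but-3-enal | COc1ccc(CO[C@@H](C=C)C=O)cc1 | intermediate
6 | methyl propiolate | C#CC(=O)OC | starting material
7 | methyl 2-[bis(2-methylpropyl)alumanyl]prop-2-enoate (vinylalane) | C=C(C(=O)OC)[Al](CC(C)C)CC(C)C | intermediate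
8 | methyl (4S)-3-hydroxy-4-[(4-methoxyphenyl)methoxy]-2-methylidenehex-5-enoate (C3 epimers) | COc1ccc(CO[C@@H](C=C)C(O)C(=C)C(=O)OC)cc1 | intermediate
9 | methyl (2Z,4S)-2-(chloromethyl)-4-[(4-methoxyphenyl)methoxy]hexa-2,5-dienoate | COc1ccc(CO[C@@H](C=C)/C=C(\CCl)C(=O)OC)cc1 | intermediate
10 | methyl (2Z,4R)-2-(chloromethyl)-4-[(4-methoxyphenyl)methoxy]-5-oxopent-2-enoate | COc1ccc(CO[C@@H](C=O)/C=C(\CCl)C(=O)OC)cc1 | intermediate
11 | ethyl 2-[(tert-butyldimethylsilyl)oxy]acetate | CCOC(=O)CO[Si](C)(C)C(C)(C)C | starting material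
12 | ethanethiol | CCS | starting material
13 | dimethylaluminium ethanethiolate | CCS[Al](C)C | intermediate
14 | S-ethyl 2-[(tert-butyldimethylsilyl)oxy]ethanethioate | CCSC(=O)CO[Si](C)(C)C(C)(C)C | intermediate
15 | tert-butyl{[2-(ethylsulfanyl)-2-[(trimethylsilyl)oxy]ethenyl]oxy}dimethylsilane (double-bond isomers) | CCSC(O[Si](C)(C)C)=CO[Si](C)(C)C(C)(C)C | intermediate
16 | (E)-but-2-enal | C/C=C/C=O | starting material
17 | S-ethyl (3S)-2-[(tert-butyldimethylsilyl)oxy]-3-methyl-5-oxopentanethioate (C2 epimers) | CCSC(=O)C(O[Si](C)(C)C(C)(C)C)[C@@H](C)CC=O | intermediate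
18 | S-ethyl (3S)-5-methoxy-3-methyloxolane-2-carbothioate (C2/C5 isomers) | CCSC(=O)C1OC(OC)C[C@@H]1C | intermediate
19 | methyl (2Z,4R,5S)-2-(chloromethyl)-5-[(2S,3S)-2-[(ethylsulfanyl)carbonyl]-5-methoxy-3-methyloxolan-2-yl]-5-hydroxy-4-[(4-methoxyphenyl)methoxy]pent-2-enoate (acetal epimers) | COc1ccc(CO[C@H](/C=C(\CCl)C(=O)OC)[C@H](O)[C@@]2(C(=O)SCC)OC(OC)C[C@@H]2C)cc1 | intermediate
20 | methyl (2Z,4R,5S)-2-(chloromethyl)-5-[(2S,3S)-2-[(ethylsulfanyl)carbonyl]-5-hydroxy-3-methyloxolan-2-yl]-5-hydroxy-4-[(4-methoxyphenyl)methoxy]pent-2-enoate (lactol epimers) | COc1ccc(CO[C@H](/C=C(\CCl)C(=O)OC)[C@H](O)[C@@]2(C(=O)SCC)OC(O)C[C@@H]2C)cc1 | intermediate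
21 | methyl 2-[(1S,2S,4S,5S,6S,7R)-5-[(ethylsulfanyl)carbonyl]-2,5,6-trihydroxy-7-[(4-methoxyphenyl)methoxy]-4-methylcycloheptyl]prop-2-enoate | COc1ccc(CO[C@@H]2[C@@H](C(=C)C(=O)OC)[C@@H](O)C[C@H](C)[C@@](O)(C(=O)SCC)[C@H]2O)cc1 | intermediate
22 | methyl 2-[(1R,2S,4S,5S,6S,7R)-5-[(ethylsulfanyl)carbonyl]-5,6-dihydroxy-7-[(4-methoxyphenyl)methoxy]-4-methyl-2-[(triethylsilyl)oxy]cycloheptyl]prop-2-enoate | COc1ccc(CO[C@@H]2[C@@H](C(=C)C(=O)OC)[C@@H](O[Si](CC)(CC)CC)C[C@H](C)[C@@](O)(C(=O)SCC)[C@H]2O)cc1 | intermediate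
23 | angelic acid, (2Z)-2-methylbut-2-enoic acid | C/C=C(/C)C(=O)O | starting material
24 | (2Z)-2-methylbut-2-enoic 2,4,6-trichlorobenzoic anhydride | C/C=C(/C)C(=O)OC(=O)c1c(Cl)cc(Cl)cc1Cl | intermediate
25 | methyl 2-[(1R,2S,4S,5S,6S,7R)-5-[(ethylsulfanyl)carbonyl]-5-hydroxy-7-[(4-methoxyphenyl)methoxy]-4-methyl-6-{[(2Z)-2-methylbut-2-enoyl]oxy}-2-[(triethylsilyl)oxy]cycloheptyl]prop-2-enoate | COc1ccc(CO[C@@H]2[C@@H](C(=C)C(=O)OC)[C@@H](O[Si](CC)(CC)CC)C[C@H](C)[C@@](O)(C(=O)SCC)[C@H]2OC(=O)/C(C)=C\C)cc1 | intermediate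
26 | (E)-prop-1-enylboronic acid | C/C=C/B(O)O | starting material
27 | methyl 2-[(1R,2S,4S,5S,6S,7R)-5-[(2E)-but-2-enoyl]-5-hydroxy-7-[(4-methoxyphenyl)methoxy]-4-methyl-6-{[(2Z)-2-methylbut-2-enoyl]oxy}-2-[(triethylsilyl)oxy]cycloheptyl]prop-2-enoate | COc1ccc(CO[C@@H]2[C@@H](C(=C)C(=O)OC)[C@@H](O[Si](CC)(CC)CC)C[C@H](C)[C@@](O)(C(=O)/C=C/C)[C@H]2OC(=O)/C(C)=C\C)cc1 | intermediate
28 | methyl 2-[(1R,2S,4S,5S,6S,7R)-5-[(2E)-but-2-enoyl]-5,7-dihydroxy-4-methyl-6-{[(2Z)-2-methylbut-2-enoyl]oxy}-2-[(triethylsilyl)oxy]cycloheptyl]prop-2-enoate | O[C@@H]1[C@@H](C(=C)C(=O)OC)[C@@H](O[Si](CC)(CC)CC)C[C@H](C)[C@@](O)(C(=O)/C=C/C)[C@H]1OC(=O)/C(C)=C\C | intermediate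
29 | (3aR,4S,6S,7S,8S,8aR)-7-[(2E)-but-2-enoyl]-7-hydroxy-6-methyl-3-methylidene-2-oxo-4-[(triethylsilyl)oxy]octahydro-2H-cyclohepta[b]furan-8-yl (2Z)-2-methylbut-2-enoate | C=C1C(=O)O[C@@H]2[C@@H]1[C@@H](O[Si](CC)(CC)CC)C[C@H](C)[C@@](O)(C(=O)/C=C/C)[C@H]2OC(=O)/C(C)=C\C | intermediate
30 | (3aS,4S,6S,7S,8S,8aR)-7-[(2E)-but-2-enoyl]-4,7-dihydroxy-6-methyl-3-methylidene-2-oxooctahydro-2H-cyclohepta[b]furan-8-yl (2Z)-2-methylbut-2-enoate | C=C1C(=O)O[C@@H]2[C@@H]1[C@@H](O)C[C@H](C)[C@@](O)(C(=O)/C=C/C)[C@H]2OC(=O)/C(C)=C\C | target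

Total step count: 16. Longest linear sequence: 12 steps (steps 1 to 6 and 11 to 16, from 1); the second branch (steps 7 to 10) joins at step 11.

Steps most likely to fail

Step 11. What may go wrong: the allylindium reagent closes the seven-membered ring too slowly, so that intermolecular allylation takes over, or the aldolate of the first stage is lost by O-alkylation with the allylic chloride or by β-lactonisation onto the thioester; the facial preferences of the two chiral halves may also be mismatched in the ring closure. The fallback sets out from 10 and 18 and comes back at 21. The aldol stage is run alone and aldol adduct 19 is isolated after a cold acidic quench. NaI in acetone (Finkelstein exchange) gives the iodide acetal F1. Aqueous acetic acid in THF hydrolyses the acetal to the iodide lactol F2. CrCl2 in THF/DMF at high dilution then closes the ring by Nozaki–Hiyama allylation with divalent chromium, through the same chair transition state, and should give 21.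

Step 14. What may go wrong: oxidative addition and alkenyl transfer are slow at the thioester, which sits on a fully substituted, hydroxylated carbon, so that protodeboronation of 26 outruns the coupling. The fallback sets out from 25 and comes back at 27. Fukuyama reduction (Et3SiH, Pd(OAc)2, acetone) converts the thioester into the aldehyde F3. Nozaki–Hiyama–Kishi addition of (E)-1-iodoprop-1-ene (CrCl2, NiCl2 cat., DMSO), which is selective for aldehydes, gives the allylic alcohol F4 as a mixture of carbinol epimers. Dess–Martin oxidation of F4 should give 27.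

Step 12. What may go wrong: poor site selectivity of the silylation between the two secondary hydroxyls. The fallback sets out from 10 and 18 and comes back at 25, replacing steps 12 and 13. Step 11 is run with angelic anhydride added to the magnesium aldolate at −78 to −40 °C before the acid stage, so that the C8 oxygen is acylated before the C4 hydroxyl exists. The angelate acetal F5 and the angelate lactol F6 are not isolated, and the ring closure with indium gives the cycloheptane angelate F7. Its only secondary hydroxyl is then silylated (Et3SiCl, imidazole) to give 25.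

Further compounds

F1 | step 11 | methyl (2Z,4R,5S)-5-[(2S,3S)-2-[(ethylsulfanyl)carbonyl]-5-methoxy-3-methyloxolan-2-yl]-5-hydroxy-2-(iodomethyl)-4-[(4-methoxyphenyl)methoxy]pent-2-enoate (iodide acetal) | COc1ccc(CO[C@H](/C=C(\CI)C(=O)OC)[C@H](O)[C@@]2(C(=O)SCC)OC(OC)C[C@@H]2C)cc1
F2 | step 11 | methyl (2Z,4R,5S)-5-[(2S,3S)-2-[(ethylsulfanyl)carbonyl]-5-hydroxy-3-methyloxolan-2-yl]-5-hydroxy-2-(iodomethyl)-4-[(4-methoxyphenyl)methoxy]pent-2-enoate (iodide lactol) | COc1ccc(CO[C@H](/C=C(\CI)C(=O)OC)[C@H](O)[C@@]2(C(=O)SCC)OC(O)C[C@@H]2C)cc1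
F3 | step 14 | methyl 2-[(1R,2S,4S,5S,6S,7R)-5-formyl-5-hydroxy-7-[(4-methoxyphenyl)methoxy]-4-methyl-6-{[(2Z)-2-methylbut-2-enoyl]oxy}-2-[(triethylsilyl)oxy]cycloheptyl]prop-2-enoate (aldehyde) | COc1ccc(CO[C@@H]2[C@@H](C(=C)C(=O)OC)[C@@H](O[Si](CC)(CC)CC)C[C@H](C)[C@@](O)(C=O)[C@H]2OC(=O)/C(C)=C\C)cc1
F4 | step 14 | methyl 2-[(1R,2S,4S,5R,6S,7R)-5-hydroxy-5-[(2E)-1-hydroxybut-2-enyl]-7-[(4-methoxyphenyl)methoxy]-4-methyl-6-{[(2Z)-2-methylbut-2-enoyl]oxy}-2-[(triethylsilyl)oxy]cycloheptyl]prop-2-enoate (allylic alcohol, carbinol epimers) | COc1ccc(CO[C@@H]2[C@@H](C(=C)C(=O)OC)[C@@H](O[Si](CC)(CC)CC)C[C@H](C)[C@@](O)(C(O)/C=C/C)[C@H]2OC(=O)/C(C)=C\C)cc1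
F5 | step 12 | methyl (2Z,4R,5S)-2-(chloromethyl)-5-[(2S,3S)-2-[(ethylsulfanyl)carbonyl]-5-methoxy-3-methyloxolan-2-yl]-4-[(4-methoxyphenyl)methoxy]-5-{[(2Z)-2-methylbut-2-enoyl]oxy}pent-2-enoate (angelate acetal) | COc1ccc(CO[C@H](/C=C(\CCl)C(=O)OC)[C@H](OC(=O)/C(C)=C\C)[C@@]2(C(=O)SCC)OC(OC)C[C@@H]2C)cc1
F6 | step 12 | methyl (2Z,4R,5S)-2-(chloromethyl)-5-[(2S,3S)-2-[(ethylsulfanyl)carbonyl]-5-hydroxy-3-methyloxolan-2-yl]-4-[(4-methoxyphenyl)methoxy]-5-{[(2Z)-2-methylbut-2-enoyl]oxy}pent-2-enoate (angelate lactol) | COc1ccc(CO[C@H](/C=C(\CCl)C(=O)OC)[C@H](OC(=O)/C(C)=C\C)[C@@]2(C(=O)SCC)OC(O)C[C@@H]2C)cc1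
F7 | step 12 | methyl 2-[(1S,2S,4S,5S,6S,7R)-5-[(ethylsulfanyl)carbonyl]-2,5-dihydroxy-7-[(4-methoxyphenyl)methoxy]-4-methyl-6-{[(2Z)-2-methylbut-2-enoyl]oxy}cycloheptyl]prop-2-enoate (cycloheptane angelate) | COc1ccc(CO[C@@H]2[C@@H](C(=C)C(=O)OC)[C@@H](O)C[C@H](C)[C@@](O)(C(=O)SCC)[C@H]2OC(=O)/C(C)=C\C)cc1
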